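**Retrosynthetic overview**
1. The last skeletal cut is the C6–CH2 bond of the propane chain. A C6 aryl triflate of the chromene is joined to the 9-BBN adduct of a ring A allylarene by B-alkyl Suzuki coupling, and both phenols are then freed from silyl ethers.
2. Feature used: pyran carbon C4 and prenyl carbon C1′ are bound to the adjacent ring B carbons C4a and C5. C4a is ortho to C8a (bearing O1) and C5 is ortho to C6, where a phenol oxygen can stand in for the chain, so ring B is treated as a 1,2,4-trioxygenated benzene (O8a, O8, O6).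
3. Key disconnection: C5–C1′, C4a–C4 and O1–C2 are made in one thermal operation from an O6 1,1-dimethylallyl ether and an O8a 1,1-dimethylpropargyl ether. The hydroxyl released at C6 becomes the triflate and leaves the molecule in the coupling.
4. The bis-ether comes from 3,4-dihydroxybenzaldehyde by O4 propargylation, O3 silylation, Baeyer–Villiger exchange of the formyl group for the third oxygen, and palladium-catalysed tert-prenylation.
5. Ring order: rings A and B are bought as benzenes, and the pyran ring is the only ring formed, in step 6.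

Key step: step 6

Remark: chromene numbering (O1, C2, C3, C4, C4a, C5 to C8, C8a; prenyl C1′ to C3′) is used for ring B atoms at every stage, also before the pyran ring exists. The target has no stereocentre and no stereogenic double bond, so no step has to set configuration.

**Step 1**
Reactants: 1 3,4-dihydroxybenzaldehyde; 2 3-chloro-3-methylbut-1-yne
Product: 3 3-hydroxy-4-(2-methylbut-3-yn-2-yloxy)benzaldehyde
Conditions: 2 (1.2 equiv), DBU (1.2 equiv), CuCl2·2H2O (1 mol%), MeCN, N2, 0 °C to rt
Reagents that add atoms: none
Why: Copper-catalysed propargylic etherification of a phenol with a tertiary propargylic chloride, in which about one equivalent of base ionises only O4–H (para to the formyl group and clearly the more acidic), so the ether should form at O4 and leave O3–H free.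

**Step 2**
Reactants: 3 3-hydroxy-4-(2-methylbut-3-yn-2-yloxy)benzaldehyde
Product: 4 4-(2-methylbut-3-yn-2-yloxy)-3-(triisopropylsilyloxy)benzaldehyde
Conditions: TIPSCl (1.3 equiv), imidazole (2.5 equiv), DMF, rt
Reagents that add atoms: triisopropylsilyl chloride, CC(C)[Si](Cl)(C(C)C)C(C)C
Why: Standard imidazole-promoted O-silylation of the one remaining phenol, which installs the bulky group that later shields C7 and leaves the aldehyde, alkyne and tertiary ether untouched.

**Step 3**
Reactants: 4 4-(2-methylbut-3-yn-2-yloxy)-3-(triisopropylsilyloxy)benzaldehyde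
Product: 6 4-(2-methylbut-3-yn-2-yloxy)-3-(triisopropylsilyloxy)phenol, via aryl formate 5 (not isolated)
Conditions: mCPBA (1.3 equiv), CH2Cl2, 0 °C to rt; then MeOH, Et3N (cat.), 0 °C
Reagents that add atoms: meta-chloroperoxybenzoic acid, OOC(=O)c1cccc(Cl)c1
Why: Baeyer–Villiger oxidation in which the electron-rich aryl group (para-alkoxy) migrates in the Criegee adduct to give formate 5, whose very labile ester is transesterified by methanol under conditions too mild to touch the aryl silyl ether or the terminal alkyne.

**Step 4**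
Reactants: 7 2-methylbut-3-en-2-ol
Product: 9 tert-butyl 2-methylbut-3-en-2-yl carbonate, via lithium alkoxide 8 (not isolated)
Conditions: n-BuLi (1.05 equiv), THF, −78 to 0 °C; then Boc2O (1.1 equiv), 0 °C to rt
Reagents that add atoms: di-tert-butyl dicarbonate, CC(C)(C)OC(=O)OC(=O)OC(C)(C)C
Why: Acylation of a preformed tertiary lithium alkoxide with Boc2O is the usual way to mixed carbonates of hindered allylic alcohols and avoids acid that would ionise the tertiary allylic centre.

**Step 5**
Reactants: 6 4-(2-methylbut-3-yn-2-yloxy)-3-(triisopropylsilyloxy)phenol; 9 tert-butyl 2-methylbut-3-en-2-yl carbonate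
Product: 10 4-(2-methylbut-3-en-2-yloxy)-1-(2-methylbut-3-yn-2-yloxy)-2-(triisopropylsilyloxy)benzene
Conditions: 9 (1.5 equiv), Pd(PPh3)4 (3 mol%), THF, 0 °C; chromatography on Et3N-washed silica, kept below 30 °C
Reagents that add atoms: none
Why: Tsuji–Trost O-allylation in which zerovalent palladium ionises the carbonate, the released tert-butoxide deprotonates the phenol, and the phenoxide attacks the more substituted terminus of the 1,1-dimethyl-π-allyl complex under kinetic control at 0 °C, where the aryl propargyl ether and the alkyne are not engaged.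

**Step 6**
Reactants: 10 4-(2-methylbut-3-en-2-yloxy)-1-(2-methylbut-3-yn-2-yloxy)-2-(triisopropylsilyloxy)benzene
Product: 16 2,2-dimethyl-5-(3-methylbut-2-enyl)-8-(triisopropylsilyloxy)-2H-chromen-6-ol, via Claisen dienone 11 (not isolated), via prenylphenol 12 (not isolated), via allenyl dienone 13 (not isolated), via allenylphenol 14 (not isolated), via ortho-quinone methide 15 (not isolated)
Conditions: PhNEt2 (degassed), Ar, 125 °C, 2 h; then 190 °C, 3 h
Reagents that add atoms: none
Why: At about 125 °C the O6 1,1-dimethylallyl ether of 10 undergoes an aromatic Claisen [3,3] shift through a chair transition state in which its CH2 terminus bonds to C5 (C5–C1′), and dienone 11 tautomerises to phenol 12. At about 190 °C the O8a 1,1-dimethylpropargyl ether shifts [3,3] with its alkyne CH terminus bonding to C4a (C4a–C4) to give allenyl dienone 13, which enolises to 14 and passes, by a 1,5-hydrogen shift from O8a–H to the central allene carbon, into the Z ortho-quinone methide 15. The pyran ring, the only ring closed, forms by a six-electron oxa-electrocyclisation of 15 that joins O1 to C2 and restores the aromaticity of ring B. The closest known reaction types are the Claisen rearrangement of aryl 1,1-dimethylallyl ethers to ortho-prenylphenols and the thermal conversion of aryl 1,1-dimethylpropargyl ethers into 2,2-dimethyl-2H-chromenes, both well established and both accelerated by their gem-dimethyl groups, so that only their succession in one flask on one ring has still to be shown. No stereocentre remains in 16, because the sp3 ring carbons of 11 and 13 are flattened on tautomerisation. The step needs site selectivity in the allyl shift (C5, not C7), which rests on the triisopropylsilyl ether at O8 crowding C7 and, as a donor meta to O6, favouring the position para to itself, while the propargyl shift can end productively only at C4a because C8 carries oxygen, and the lower barrier of the tertiary allyl ether means that C5 is attacked while C4a still bears only hydrogen.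

**Step 7**
Reactants: 16 2,2-dimethyl-5-(3-methylbut-2-enyl)-8-(triisopropylsilyloxy)-2H-chromen-6-ol
Product: 17 2,2-dimethyl-5-(3-methylbut-2-enyl)-8-(triisopropylsilyloxy)-2H-chromen-6-yl trifluoromethanesulfonate
Conditions: Tf2O (1.2 equiv), pyridine (3 equiv), CH2Cl2, −78 to 0 °C
Reagents that add atoms: trifluoromethanesulfonic anhydride, O=S(=O)(OS(=O)(=O)C(F)(F)F)C(F)(F)F
Why: O-sulfonylation of the single free phenol with Tf2O in buffered, cold medium turns the oxygen handle at C6 into a cross-coupling leaving group without protonating the prenyl or chromene alkenes.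

**Step 8**
Reactants: 18 4-bromo-3-methoxyphenol
Product: 19 (4-bromo-3-methoxyphenoxy)triisopropylsilane
Conditions: TIPSCl (1.2 equiv), imidazole (2.5 equiv), DMF, rt
Reagents that add atoms: triisopropylsilyl chloride, CC(C)[Si](Cl)(C(C)C)C(C)C
Why: Routine phenol silylation that removes the acidic proton before the organomagnesium step and uses the same group as on ring B, so that one fluoride treatment clears both at the end.

**Step 9**
Reactants: 19 (4-bromo-3-methoxyphenoxy)triisopropylsilane; 20 allyl bromide
Product: 22 (4-allyl-3-methoxyphenoxy)triisopropylsilane, via arylmagnesium bromide 21 (not isolated)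
Conditions: Mg turnings (1.3 equiv), I2 (cat.), THF, reflux; then 20 (1.5 equiv), 0 °C to rt
Reagents that add atoms: none
Why: Grignard formation from an ortho-methoxy aryl bromide followed by the classical allylation of an arylmagnesium halide with allyl bromide, which gives the same allylarene by either direct or allylic displacement and leaves the silyl ether intact.

**Step 10**
Reactants: 22 (4-allyl-3-methoxyphenoxy)triisopropylsilane; 17 2,2-dimethyl-5-(3-methylbut-2-enyl)-8-(triisopropylsilyloxy)-2H-chromen-6-yl trifluoromethanesulfonate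
Product: 24 6-{3-[2-methoxy-4-(triisopropylsilyloxy)phenyl]propyl}-2,2-dimethyl-5-(3-methylbut-2-enyl)-8-(triisopropylsilyloxy)-2H-chromene, via B-alkyl-9-BBN borane 23 (not isolated)
Conditions: 22 (1.3 equiv), 9-BBN (0.5 M in THF, 1.35 equiv), 0 °C to rt; then K3PO4 (3 M aq., 3 equiv); then 17, PdCl2(dppf) (5 mol%), THF/DMF, 60 °C
Reagents that add atoms: none
Why: Anti-Markovnikov hydroboration of the terminal alkene gives primary borane 23, whose hydroxy-ate complex transmetallates to the arylpalladium species from 17 in a B-alkyl Suzuki–Miyaura coupling, with dppf favouring reductive elimination over β-hydride elimination and the aqueous base destroying surplus 9-BBN before the prenyl and chromene alkenes enter the flask.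

**Step 11**
Reactants: 24 6-{3-[2-methoxy-4-(triisopropylsilyloxy)phenyl]propyl}-2,2-dimethyl-5-(3-methylbut-2-enyl)-8-(triisopropylsilyloxy)-2H-chromene
Product: 25 kazinol N, 6-[3-(4-hydroxy-2-methoxyphenyl)propyl]-2,2-dimethyl-5-(3-methylbut-2-enyl)-2H-chromen-8-ol
Conditions: TBAF (2.5 equiv), AcOH (2.5 equiv), THF, 0 °C
Reagents that add atoms: none
Why: Fluoride-induced cleavage of both aryl silyl ethers, buffered with acetic acid so that the electron-rich phenols are released in protonated form and neither the chromene nor the prenyl group meets strong acid or base.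

**Compound list**
1 | 3,4-dihydroxybenzaldehyde | O=Cc1ccc(O)c(O)c1 | starting material
2 | 3-chloro-3-methylbut-1-yne | CC(C)(Cl)C#C | starting material
3 | 3-hydroxy-4-(2-methylbut-3-yn-2-yloxy)benzaldehyde | O=Cc1ccc(OC(C)(C)C#C)c(O)c1 | intermediate
4 | 4-(2-methylbut-3-yn-2-yloxy)-3-(triisopropylsilyloxy)benzaldehyde | O=Cc1ccc(OC(C)(C)C#C)c(O[Si](C(C)C)(C(C)C)C(C)C)c1 | intermediate
5 | 4-(2-methylbut-3-yn-2-yloxy)-3-(triisopropylsilyloxy)phenyl formate | O=COc1ccc(OC(C)(C)C#C)c(O[Si](C(C)C)(C(C)C)C(C)C)c1 | intermediate
6 | 4-(2-methylbut-3-yn-2-yloxy)-3-(triisopropylsilyloxy)phenol | Oc1ccc(OC(C)(C)C#C)c(O[Si](C(C)C)(C(C)C)C(C)C)c1 | intermediate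
7 | 2-methylbut-3-en-2-ol | CC(C)(O)C=C | starting material
8 | lithium 2-methylbut-3-en-2-olate | [Li+].[O-]C(C)(C)C=C | intermediate
9 | tert-butyl 2-methylbut-3-en-2-yl carbonate | CC(C)(C)OC(=O)OC(C)(C)C=C | intermediate
10 | 4-(2-methylbut-3-en-2-yloxy)-1-(2-methylbut-3-yn-2-yloxy)-2-(triisopropylsilyloxy)benzene | C#CC(C)(C)Oc1ccc(OC(C)(C)C=C)cc1O[Si](C(C)C)(C(C)C)C(C)C | intermediate
11 | 6-(3-methylbut-2-enyl)-4-(2-methylbut-3-yn-2-yloxy)-3-(triisopropylsilyloxy)cyclohexa-2,4-dien-1-one (racemic, transient) | O=C1C=C(O[Si](C(C)C)(C(C)C)C(C)C)C(OC(C)(C)C#C)=CC1CC=C(C)C | intermediate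
12 | 2-(3-methylbut-2-enyl)-4-(2-methylbut-3-yn-2-yloxy)-5-(triisopropylsilyloxy)phenol | C#CC(C)(C)Oc1cc(CC=C(C)C)c(O)cc1O[Si](C(C)C)(C(C)C)C(C)C | intermediate
13 | 4-hydroxy-6-(3-methylbuta-1,2-dienyl)-5-(3-methylbut-2-enyl)-2-(triisopropylsilyloxy)cyclohexa-2,4-dien-1-one (racemic, transient) | O=C1C(O[Si](C(C)C)(C(C)C)C(C)C)=CC(O)=C(CC=C(C)C)C1C=C=C(C)C | intermediate
14 | 3-(3-methylbuta-1,2-dienyl)-2-(3-methylbut-2-enyl)-5-(triisopropylsilyloxy)benzene-1,4-diol | Oc1c(O[Si](C(C)C)(C(C)C)C(C)C)cc(O)c(CC=C(C)C)c1C=C=C(C)C | intermediate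
15 | (6Z)-4-hydroxy-5-(3-methylbut-2-enyl)-6-(3-methylbut-2-enylidene)-2-(triisopropylsilyloxy)cyclohexa-2,4-dien-1-one | CC(C)=C/C=C1\C(=O)C(O[Si](C(C)C)(C(C)C)C(C)C)=CC(O)=C1CC=C(C)C | intermediate
16 | 2,2-dimethyl-5-(3-methylbut-2-enyl)-8-(triisopropylsilyloxy)-2H-chromen-6-ol | Oc1cc(O[Si](C(C)C)(C(C)C)C(C)C)c2OC(C)(C)C=Cc2c1CC=C(C)C | intermediate
17 | 2,2-dimethyl-5-(3-methylbut-2-enyl)-8-(triisopropylsilyloxy)-2H-chromen-6-yl trifluoromethanesulfonate | O=S(=O)(Oc1cc(O[Si](C(C)C)(C(C)C)C(C)C)c2OC(C)(C)C=Cc2c1CC=C(C)C)C(F)(F)F | intermediate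
18 | 4-bromo-3-methoxyphenol | COc1cc(O)ccc1Br | starting material
19 | (4-bromo-3-methoxyphenoxy)triisopropylsilane | COc1cc(O[Si](C(C)C)(C(C)C)C(C)C)ccc1Br | intermediate
20 | allyl bromide | C=CCBr | starting material
21 | [2-methoxy-4-(triisopropylsilyloxy)phenyl]magnesium bromide | COc1cc(O[Si](C(C)C)(C(C)C)C(C)C)ccc1[Mg]Br | intermediate
22 | (4-allyl-3-methoxyphenoxy)triisopropylsilane | COc1cc(O[Si](C(C)C)(C(C)C)C(C)C)ccc1CC=C | intermediate
23 | 9-{3-[2-methoxy-4-(triisopropylsilyloxy)phenyl]propyl}-9-borabicyclo[3.3.1]nonane | COc1cc(O[Si](C(C)C)(C(C)C)C(C)C)ccc1CCCB1C2CCCC1CCC2 | intermediate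
24 | 6-{3-[2-methoxy-4-(triisopropylsilyloxy)phenyl]propyl}-2,2-dimethyl-5-(3-methylbut-2-enyl)-8-(triisopropylsilyloxy)-2H-chromene | COc1cc(O[Si](C(C)C)(C(C)C)C(C)C)ccc1CCCc1cc(O[Si](C(C)C)(C(C)C)C(C)C)c2OC(C)(C)C=Cc2c1CC=C(C)C | intermediate
25 | kazinol N | COc1cc(O)ccc1CCCc1cc(O)c2c(c1CC=C(C)C)C=CC(C)(C)O2 | target

**Step count**
Total step count: 11.
Longest linear sequence: 8 steps (steps 1, 2, 3, 5, 6, 7, 10, 11).

**Steps most likely to fail**

**Step 6.**
- What may go wrong: part of the allyl shift may run to C7. The tertiary allyl ether may fragment with loss of isoprene before it rearranges. The free, oxidisable phenol released in the first stage may degrade during the hotter second stage.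
- Fallback: the cascade is given up for two separate rearrangements, with the handle installed between them.
- Route: setting out from 10, heating is limited to about 110 °C in toluene, and 12 is isolated at that point and freed from any C7 isomer by chromatography.
- The phenol of 12 is capped at once with Tf2O and pyridine in CH2Cl2 to give 2-(3-methylbut-2-enyl)-4-(2-methylbut-3-yn-2-yloxy)-5-(triisopropylsilyloxy)phenyl trifluoromethanesulfonate F1.
- F1 no longer has a free phenol. It is taken alone through the propargyl ether to chromene rearrangement (1,2-dichlorobenzene, 170 °C) and comes back to the route at 17.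

**Step 10.**
- What may go wrong: oxidative addition into the electron-rich, ortho-substituted C6–O triflate bond may be slow. Base-induced S–O cleavage of the triflate, protodeboronation of the borane, β-hydride elimination or partial loss of the silyl ethers could then take over.
- Fallback: the boron nucleophile and its aqueous base are replaced by an organozinc reagent.
- Route: setting out from 22, borane 23 is made as before and oxidised (NaOH, H2O2, 0 °C) to 3-[2-methoxy-4-(triisopropylsilyloxy)phenyl]propan-1-ol F2.
- An Appel reaction (I2, PPh3, imidazole, CH2Cl2) gives [4-(3-iodopropyl)-3-methoxyphenoxy]triisopropylsilane F3.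
- Zinc insertion (Zn dust, LiCl, THF, 40 °C) gives {3-[2-methoxy-4-(triisopropylsilyloxy)phenyl]propyl}zinc iodide F4.
- Negishi coupling of F4 with 17 (Pd(OAc)2, SPhos, THF, 50 °C) comes back to the route at 24.

**Step 5.**
- What may go wrong: the phenoxide may attack the primary allyl terminus. Palladium may re-ionise the tertiary ether so that it drifts to the linear prenyl ether. The labile product may start its Claisen shift during isolation.
- Fallback: the vinyl group is built by olefination instead of allylic substitution.
- Route: setting out from 6, alkylation with ethyl 2-bromo-2-methylpropanoate (K2CO3, MeCN, 60 °C) gives ethyl 2-methyl-2-[4-(2-methylbut-3-yn-2-yloxy)-3-(triisopropylsilyloxy)phenoxy]propanoate F5.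
- Partial reduction (i-Bu2AlH, toluene, −78 °C) gives 2-methyl-2-[4-(2-methylbut-3-yn-2-yloxy)-3-(triisopropylsilyloxy)phenoxy]propanal F6.
- Wittig methylenation of this non-enolisable aldehyde (MePPh3Br, KN(SiMe3)2, THF, 0 °C) comes back to the route at 10.

**Further compounds**
F1 | step 6 | 2-(3-methylbut-2-enyl)-4-(2-methylbut-3-yn-2-yloxy)-5-(triisopropylsilyloxy)phenyl trifluoromethanesulfonate | C#CC(C)(C)Oc1cc(CC=C(C)C)c(OS(=O)(=O)C(F)(F)F)cc1O[Si](C(C)C)(C(C)C)C(C)C
F2 | step 10 | 3-[2-methoxy-4-(triisopropylsilyloxy)phenyl]propan-1-ol | COc1cc(O[Si](C(C)C)(C(C)C)C(C)C)ccc1CCCO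
F3 | step 10 | [4-(3-iodopropyl)-3-methoxyphenoxy]triisopropylsilane | COc1cc(O[Si](C(C)C)(C(C)C)C(C)C)ccc1CCCI
F4 | step 10 | {3-[2-methoxy-4-(triisopropylsilyloxy)phenyl]propyl}zinc iodide | COc1cc(O[Si](C(C)C)(C(C)C)C(C)C)ccc1CCC[Zn]I
F5 | step 5 | ethyl 2-methyl-2-[4-(2-methylbut-3-yn-2-yloxy)-3-(triisopropylsilyloxy)phenoxy]propanoate | CCOC(=O)C(C)(C)Oc1ccc(OC(C)(C)C#C)c(O[Si](C(C)C)(C(C)C)C(C)C)c1
F6 | step 5 | 2-methyl-2-[4-(2-methylbut-3-yn-2-yloxy)-3-(triisopropylsilyloxy)phenoxy]propanal | O=CC(C)(C)Oc1ccc(OC(C)(C)C#C)c(O[Si](C(C)C)(C(C)C)C(C)C)c1
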